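**Retrosynthetic overview**

- The target is an 18-membered ring: ring A (1,4-phenylene) –CH2CH2– ring B (3-methoxy-1,2-phenylene) –O– ring C (1,3-phenylene) –CH2CH2– ring D (4-hydroxy-1,3-phenylene) –O– back to ring A. The strategy rests on the fact that the hydroxyl carbon C4 of ring D is ortho to C3, the carbon bearing the ether oxygen to ring A. A nitro group on C4 therefore activates a C3–F bond for SNAr and is afterwards converted into the OH.
- Last disconnection: C4–OH of ring D back to C4–NH2 and C4–NO2 (hydrogenation, diazotisation, copper-mediated hydrolysis).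
- Key disconnection: the O(ring A)–C3(ring D) bond, formed by intramolecular SNAr of the ring A phenoxide on a 3-fluoro-4-nitrophenyl terminus. This closes the only ring made in the route, the macrocycle; all four benzene rings are bought.
- The seco phenol is built linearly: formyl-activated SNAr (B–O–C ether), Wittig methylenation, hydroboration/B-alkyl Suzuki coupling to a THP-protected ring A bromide, vinylation of the ring C chloride, a second hydroboration/Suzuki coupling to 4-bromo-2-fluoro-1-nitrobenzene, and THP removal.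

Key step: step 7

Remark: compound 5 is used as the racemate. Its acetal carbon is the only stereocentre in the route, it is removed in step 6, and the target has none.

**Route**

Step 1
Reactants: 1 2-fluoro-3-methoxybenzaldehyde; 2 3-chlorophenol
Product: 3 2-(3-chlorophenoxy)-3-methoxybenzaldehyde
Conditions: K2CO3, DMAc, 130 °C
Reagents that add atoms: none
Why: Nucleophilic aromatic substitution (SNAr): the formyl group ortho to fluorine stabilises the Meisenheimer adduct, so the phenoxide of 2 should displace fluoride and set the hindered B–O–C ether in an intermolecular step, the aryl chloride staying inert.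

Step 2
Reactants: 3 2-(3-chlorophenoxy)-3-methoxybenzaldehyde
Product: 4 2-(3-chlorophenoxy)-1-ethenyl-3-methoxybenzene
Conditions: MePPh3Br, KOtBu, THF, 0 °C to rt
Reagents that add atoms: methyltriphenylphosphonium bromide, C[P+](c1ccccc1)(c1ccccc1)c1ccccc1.[Br-]
Why: Wittig methylenation of an aromatic aldehyde with the non-stabilised ylide should give the ring B styrene, and nothing else in 3 reacts with the ylide.

Step 3
Reactants: 4 2-(3-chlorophenoxy)-1-ethenyl-3-methoxybenzene; 5 2-(4-bromophenoxy)tetrahydro-2H-pyran (racemic)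
Product: 7 2-(4-{2-[2-(3-chlorophenoxy)-3-methoxyphenyl]ethyl}phenoxy)tetrahydro-2H-pyran (racemic), via alkyl-9-BBN borane 6 (not isolated)
Conditions: 9-BBN, THF, 0 °C to rt; then 5, PdCl2(dppf), K3PO4 (3 M aq.), DMF, 60 °C
Reagents that add atoms: none
Why: Anti-Markovnikov hydroboration of the styrene with 9-BBN followed by B-alkyl Suzuki–Miyaura coupling should form the A–B ethylene bridge at the aryl bromide of 5 only, because the unactivated ring C chloride does not undergo oxidative addition with the dppf-ligated catalyst at this temperature.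

Step 4
Reactants: 7 2-(4-{2-[2-(3-chlorophenoxy)-3-methoxyphenyl]ethyl}phenoxy)tetrahydro-2H-pyran (racemic)
Product: 8 2-(4-{2-[2-(3-ethenylphenoxy)-3-methoxyphenyl]ethyl}phenoxy)tetrahydro-2H-pyran (racemic)
Conditions: vinylboronic acid pinacol ester, Pd(OAc)2, SPhos, K3PO4, 1,4-dioxane/H2O, 90 °C
Reagents that add atoms: 4,4,5,5-tetramethyl-2-vinyl-1,3,2-dioxaborolane (vinylboronic acid pinacol ester), C=CB1OC(C)(C)C(C)(C)O1
Why: Suzuki–Miyaura vinylation of an unactivated aryl chloride, for which the electron-rich biaryl phosphine SPhos drives oxidative addition; the THP acetal is stable to the aqueous base.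

Step 5
Reactants: 8 2-(4-{2-[2-(3-ethenylphenoxy)-3-methoxyphenyl]ethyl}phenoxy)tetrahydro-2H-pyran (racemic); 9 4-bromo-2-fluoro-1-nitrobenzene
Product: 11 2-{4-[2-(2-{3-[2-(3-fluoro-4-nitrophenyl)ethyl]phenoxy}-3-methoxyphenyl)ethyl]phenoxy}tetrahydro-2H-pyran (racemic), via alkyl-9-BBN borane 10 (not isolated)
Conditions: 9-BBN, THF, 0 °C to rt; then 9, PdCl2(dppf), K2CO3 (2 M aq.), THF, 50 °C
Reagents that add atoms: none
Why: A second hydroboration/B-alkyl Suzuki–Miyaura coupling should form the C–D ethylene bridge; the electron-poor C–Br bond of 9 adds readily to zerovalent palladium, so carbonate at 50 °C should suffice and the activated C–F bond, which does not insert palladium, should be kept.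

Step 6
Reactants: 11 2-{4-[2-(2-{3-[2-(3-fluoro-4-nitrophenyl)ethyl]phenoxy}-3-methoxyphenyl)ethyl]phenoxy}tetrahydro-2H-pyran (racemic)
Product: 12 4-[2-(2-{3-[2-(3-fluoro-4-nitrophenyl)ethyl]phenoxy}-3-methoxyphenyl)ethyl]phenol (seco phenol)
Conditions: TsOH·H2O (cat.), MeOH/THF, rt
Reagents that add atoms: none
Why: Acid-catalysed transacetalisation cleaves the THP ether without ever forming a phenoxide, so the fluoronitroarene cannot react before the dilution step.

Step 7
Reactants: 12 4-[2-(2-{3-[2-(3-fluoro-4-nitrophenyl)ethyl]phenoxy}-3-methoxyphenyl)ethyl]phenol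
Product: 13 nitro macrocycle (the 18-membered ring A–CH2CH2–B–O–C–CH2CH2–D–O–A of the target with NO2 in place of OH on C4 of ring D)
Conditions: K2CO3, DMF, 0.002 M (slow addition of 12), 50 °C
Reagents that add atoms: none
Why: K2CO3 turns the ring A phenol into its phenoxide, which adds to C3 of ring D to give a Meisenheimer anion whose charge is taken up by the nitro group on the neighbouring C4, and loss of fluoride then gives the diaryl ether. The closest known reaction type is the intramolecular SNAr cycloetherification of phenoxides on ortho-fluoronitroarenes, an established way to close macrocyclic diaryl ethers. The 18-membered ring is closed end to end by forming the O–C3 bond between ring A and ring D, the two flexible ethylene bridges and the bent B–O–C ether letting the chain ends meet. No stereocentre is formed, and no stable atropisomer is expected in a ring of this size. Site selectivity is built in, because 12 holds one phenol and one activated C–F bond while the other aryl ethers are inert; ring closure against oligomerisation is secured by high dilution and slow addition.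

Step 8
Reactants: 13 nitro macrocycle
Product: 14 amino macrocycle (NH2 on C4 of ring D)
Conditions: H2 (1 atm), Pd/C (10 wt% palladium on carbon), EtOAc/EtOH, rt
Reagents that add atoms: none
Why: Catalytic hydrogenation of an aromatic nitro group to the aniline; the molecule holds no halide or benzylic C–O bond that could be cleaved.

Step 9
Reactants: 14 amino macrocycle
Product: 16 CNP0309263.0 (OH on C4 of ring D), via macrocyclic diazonium tetrafluoroborate 15 (not isolated)
Conditions: NaNO2, HBF4 (48% aq.), MeCN/H2O, 0 °C; then Cu(NO3)2 (large excess), Cu2O (substoichiometric), H2O, rt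
Reagents that add atoms: water, O
Why: Diazotisation followed by copper-mediated hydroxydediazoniation (Sandmeyer-type): monovalent copper reduces the diazonium ion to the aryl radical, which the large excess of aquated divalent copper should convert into the phenol at room temperature, placing the OH on the carbon that carried the nitro group.

**Compound list**

1 | 2-fluoro-3-methoxybenzaldehyde | COc1cccc(C=O)c1F | starting material
2 | 3-chlorophenol | Oc1cccc(Cl)c1 | starting material
3 | 2-(3-chlorophenoxy)-3-methoxybenzaldehyde | COc1cccc(C=O)c1Oc1cccc(Cl)c1 | intermediate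
4 | 2-(3-chlorophenoxy)-1-ethenyl-3-methoxybenzene | COc1cccc(C=C)c1Oc1cccc(Cl)c1 | intermediate
5 | 2-(4-bromophenoxy)tetrahydro-2H-pyran (racemic) | Brc1ccc(OC2CCCCO2)cc1 | starting material
6 | 9-{2-[2-(3-chlorophenoxy)-3-methoxyphenyl]ethyl}-9-borabicyclo[3.3.1]nonane | COc1cccc(CCB2C3CCCC2CCC3)c1Oc1cccc(Cl)c1 | intermediate
7 | 2-(4-{2-[2-(3-chlorophenoxy)-3-methoxyphenyl]ethyl}phenoxy)tetrahydro-2H-pyran (racemic) | COc1cccc(CCc2ccc(OC3CCCCO3)cc2)c1Oc1cccc(Cl)c1 | intermediate
8 | 2-(4-{2-[2-(3-ethenylphenoxy)-3-methoxyphenyl]ethyl}phenoxy)tetrahydro-2H-pyran (racemic) | COc1cccc(CCc2ccc(OC3CCCCO3)cc2)c1Oc1cccc(C=C)c1 | intermediate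
9 | 4-bromo-2-fluoro-1-nitrobenzene | O=[N+]([O-])c1ccc(Br)cc1F | starting material
10 | 9-{2-[3-(2-methoxy-6-{2-[4-(tetrahydro-2H-pyran-2-yloxy)phenyl]ethyl}phenoxy)phenyl]ethyl}-9-borabicyclo[3.3.1]nonane (racemic) | COc1cccc(CCc2ccc(OC3CCCCO3)cc2)c1Oc1cccc(CCB2C3CCCC2CCC3)c1 | intermediate
11 | 2-{4-[2-(2-{3-[2-(3-fluoro-4-nitrophenyl)ethyl]phenoxy}-3-methoxyphenyl)ethyl]phenoxy}tetrahydro-2H-pyran (racemic) | COc1cccc(CCc2ccc(OC3CCCCO3)cc2)c1Oc1cccc(CCc2ccc([N+](=O)[O-])c(F)c2)c1 | intermediate
12 | 4-[2-(2-{3-[2-(3-fluoro-4-nitrophenyl)ethyl]phenoxy}-3-methoxyphenyl)ethyl]phenol | COc1cccc(CCc2ccc(O)cc2)c1Oc1cccc(CCc2ccc([N+](=O)[O-])c(F)c2)c1 | intermediate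
13 | nitro macrocycle (18-membered ring, NO2 on C4 of ring D) | COc1cccc2c1Oc1cccc(c1)CCc1ccc([N+](=O)[O-])c(c1)Oc1ccc(cc1)CC2 | intermediate
14 | amino macrocycle (NH2 on C4 of ring D) | COc1cccc2c1Oc1cccc(c1)CCc1ccc(N)c(c1)Oc1ccc(cc1)CC2 | intermediate
15 | macrocyclic diazonium tetrafluoroborate (N2+ on C4 of ring D) | COc1cccc2c1Oc1cccc(c1)CCc1ccc([N+]#N)c(c1)Oc1ccc(cc1)CC2.F[B-](F)(F)F | intermediate
16 | CNP0309263.0 (OH on C4 of ring D) | COc1cccc2c1Oc1cccc(c1)CCc1ccc(O)c(c1)Oc1ccc(cc1)CC2 | target

**Step count**

Total: 9 steps. Longest linear sequence: 9 steps (1 to 16).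

**Steps most likely to fail, with fallbacks**

1. Step 7. Intermolecular etherification to dimers and oligomers may outrun closure of the 18-membered ring, or closure may be slow if the chain ends are held apart. Fallback, setting out from 8 and returning at 13: the macrocycle would be closed at the C–D ethylene bridge after the diaryl ether has been made intermolecularly.
 - The THP ether of 8 would be cleaved (TsOH·H2O, MeOH/THF) to 4-{2-[2-(3-ethenylphenoxy)-3-methoxyphenyl]ethyl}phenol F1.
 - Intermolecular SNAr of F1 with 9 (K2CO3, DMF, rt) should displace only the fluoride ortho to the nitro group and give 4-bromo-2-(4-{2-[2-(3-ethenylphenoxy)-3-methoxyphenyl]ethyl}phenoxy)-1-nitrobenzene F2.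
 - Hydroboration of the styrene with 9-BBN in THF would give 9-{2-[3-(2-{2-[4-(5-bromo-2-nitrophenoxy)phenyl]ethyl}-6-methoxyphenoxy)phenyl]ethyl}-9-borabicyclo[3.3.1]nonane F3.
 - Without isolation, F3 would be added slowly to PdCl2(dppf) and K2CO3 (aq.) in THF at high dilution, so that an intramolecular B-alkyl Suzuki–Miyaura coupling closes the ring to 13.

2. Step 5. Attack of hydroxide or carbonate on the activated C–F bond during the basic aqueous coupling, or protodeboronation and β-hydride elimination of the alkylborane, may erode the product. Fallback, setting out from 8 and returning at 11: a Mizoroki–Heck reaction of the styrene 8 with 9 under amine base without water (Pd(OAc)2, P(o-tol)3, Et3N, MeCN, 80 °C) would give the stilbene 2-{4-[2-(2-{3-[(E)-2-(3-fluoro-4-nitrophenyl)ethenyl]phenoxy}-3-methoxyphenyl)ethyl]phenoxy}tetrahydro-2H-pyran F4. Diimide reduction of the alkene (TsNHNH2, NaOAc, THF/H2O, reflux), which leaves the nitro group and the C–F bond alone, would then give 11.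

3. Step 9. The ring D aryl radical may be captured by the neighbouring ring A (closure to a dibenzofuran) or may abstract hydrogen from the co-solvent before divalent copper delivers the hydroxyl group. Fallback, setting out from 14 and returning at 16: the diazonium salt 15, made as in step 9, would be treated with KI in MeCN/H2O, where iodine transfer to the radical is faster than cyclisation, to give the iodo macrocycle (I on C4 of ring D) F5. Copper-catalysed hydroxylation of the aryl iodide (CuI, 1,10-phenanthroline, KOH, DMSO/H2O, 100 °C) would then give 16.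

**Further compounds**

F1 | step 7 | 4-{2-[2-(3-ethenylphenoxy)-3-methoxyphenyl]ethyl}phenol | COc1cccc(CCc2ccc(O)cc2)c1Oc1cccc(C=C)c1
F2 | step 7 | 4-bromo-2-(4-{2-[2-(3-ethenylphenoxy)-3-methoxyphenyl]ethyl}phenoxy)-1-nitrobenzene | COc1cccc(CCc2ccc(Oc3cc(Br)ccc3[N+](=O)[O-])cc2)c1Oc1cccc(C=C)c1
F3 | step 7 | 9-{2-[3-(2-{2-[4-(5-bromo-2-nitrophenoxy)phenyl]ethyl}-6-methoxyphenoxy)phenyl]ethyl}-9-borabicyclo[3.3.1]nonane | COc1cccc(CCc2ccc(Oc3cc(Br)ccc3[N+](=O)[O-])cc2)c1Oc1cccc(CCB2C3CCCC2CCC3)c1
F4 | step 5 | 2-{4-[2-(2-{3-[(E)-2-(3-fluoro-4-nitrophenyl)ethenyl]phenoxy}-3-methoxyphenyl)ethyl]phenoxy}tetrahydro-2H-pyran (racemic) | COc1cccc(CCc2ccc(OC3CCCCO3)cc2)c1Oc1cccc(/C=C/c2ccc([N+](=O)[O-])c(F)c2)c1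
F5 | step 9 | iodo macrocycle (I on C4 of ring D) | COc1cccc2c1Oc1cccc(c1)CCc1ccc(I)c(c1)Oc1ccc(cc1)CC2
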